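Numbering (daucane): C1 quaternary fusion carbon (methyl C15), C2 and C3 ring CH2, C4 isopropyl carbinol, C5 fusion CH, C6 acyloxy CH, C7 CH2, C8 (methyl C14)=C9H, C10 free carbinol CH. β is the face of H5, O6, O10 and the isopropyl group, α that of O4 and C15.
Enabling feature: with C6 at the enol level, the seven-membered ring (C1, C5 to C10) is a 1,4-cycloheptadiene (C5=C6, C8=C9), the product pattern of a cis-divinylcyclopropane Cope shift. It divides into the diene C7=C6–C5=C1 seated on the five-membered ring (C1 to C5) and the three-carbon unit C8–C9–C10.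
Cuts, in retrosynthetic order: the anisoate C–O6 bond and the O10 silyl group; C6–H and C5–H (back to a C5=C6 silyl enol ether); the C14 methyl back to an ester; C1–C10 and C7–C8 together (through a transient C6–C8 bond); C1=C5 of the cyclopentene (aldol) and, before it, the C1=C6 alkene of terpinen-4-ol.
Forward: the terpene cyclohexene is opened and re-closed as the five-membered ring. O4 and O6 are tied by an iPr2Si bridge that locks the 2-silyloxydiene s-cis. One rhodium-carbenoid step then builds the cyclopropane and the seven-membered ring, and redox adjustment, acylation and desilylation follow.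
Stereochemistry: C4 comes from (S)-terpinen-4-ol; C1 and C10 from the key step (bridge-imposed twist of the diene reinforced by Rh2(S-DOSP)4, E enol ether, boat transition state); C5 from β-face protonation of the enol; C6 from hydride delivered by O4.
Key step: step 10

Assumption: commercial (S)-(+)-terpinen-4-ol is used as a single enantiomer (scalemic lots are upgraded first), because C4 accompanies or controls every later centre.

Step 1
Reactants: 1 (S)-terpinen-4-ol
Product: 2 (S)-terpinen-4-yl triethylsilyl ether
Conditions: Et3SiOTf, 2,6-lutidine, CH2Cl2, 0 °C to rt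
Reagents that add atoms: triethylsilyl trifluoromethanesulfonate, CC[Si](CC)(CC)OS(=O)(=O)C(F)(F)F
Why: O-silylation with a silyl triflate and a hindered pyridine base is the routine way to cap a crowded tertiary alcohol, leaves the alkene and C4 untouched, and prevents hemiketal formation once the ring is cleaved.

Step 2
Reactants: 2 (S)-terpinen-4-yl triethylsilyl ether
Product: 4 (S)-6-oxo-3-(propan-2-yl)-3-(triethylsilyloxy)heptanal, via secondary ozonide 3 (not isolated)
Conditions: O3, CH2Cl2, −78 °C; Me2S, −78 °C to rt
Reagents that add atoms: ozone, [O-][O+]=O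
Why: Ozonolysis with reductive work-up cleaves the only C=C bond and differentiates its carbons as methyl ketone (future C1) and aldehyde (future C6) without touching C4.

Step 3
Reactants: 4 (S)-6-oxo-3-(propan-2-yl)-3-(triethylsilyloxy)heptanal
Product: 5 (R)-2-methyl-5-(propan-2-yl)-5-(triethylsilyloxy)cyclopent-1-ene-1-carbaldehyde
Conditions: piperidine (0.3 equiv), AcOH (0.3 equiv), 4 Å MS, toluene, 50 °C
Reagents that add atoms: none
Why: In this amine-catalysed intramolecular aldol condensation only the aldehyde forms an enamine, so its α-carbon (C5) attacks the ketone carbon (C1) in a 5-enolexo closure and loss of water gives the tetrasubstituted enal instead of the acetylcyclopentene that hydroxide would give, while the fully substituted C4 speeds ring closure enough to hold β-elimination of silanol in check at moderate temperature.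

Step 4
Reactants: 5 (R)-2-methyl-5-(propan-2-yl)-5-(triethylsilyloxy)cyclopent-1-ene-1-carbaldehyde
Product: 6 1-[(R)-2-methyl-5-(propan-2-yl)-5-(triethylsilyloxy)cyclopent-1-en-1-yl]ethan-1-ol (both carbinol epimers)
Conditions: MeMgBr, Et2O, −78 to 0 °C; aq NH4Cl
Reagents that add atoms: methylmagnesium bromide, C[Mg]Br
Why: Grignard 1,2-addition is secured by the fully substituted β-carbon of the enal, and the new carbinol centre forms without control but is erased in the next step.

Step 5
Reactants: 6 1-[(R)-2-methyl-5-(propan-2-yl)-5-(triethylsilyloxy)cyclopent-1-en-1-yl]ethan-1-ol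
Product: 7 1-[(R)-2-methyl-5-(propan-2-yl)-5-(triethylsilyloxy)cyclopent-1-en-1-yl]ethan-1-one
Conditions: Dess–Martin periodinane, CH2Cl2, 0 °C to rt
Reagents that add atoms: none
Why: Dess–Martin oxidation of a secondary allylic alcohol gives the enone under mild conditions and removes the stereorandom centre.

Step 6
Reactants: 7 1-[(R)-2-methyl-5-(propan-2-yl)-5-(triethylsilyloxy)cyclopent-1-en-1-yl]ethan-1-one
Product: 8 1-[(R)-5-hydroxy-2-methyl-5-(propan-2-yl)cyclopent-1-en-1-yl]ethan-1-one
Conditions: HF·pyridine, THF, 0 °C to rt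
Reagents that add atoms: none
Why: Fluoride-driven desilylation frees O4, and the tertiary allylic alcohol resists ionisation because its alkene is conjugated with the acetyl group.

Step 7
Reactants: 8 1-[(R)-5-hydroxy-2-methyl-5-(propan-2-yl)cyclopent-1-en-1-yl]ethan-1-one
Product: 9 (7aR)-5-methyl-4-methylidene-2,2,7a-tri(propan-2-yl)-4,6,7,7a-tetrahydrocyclopenta[d][1,3,2]dioxasiline (silylene-bridged 2-silyloxydiene)
Conditions: iPr2Si(OTf)2, Et3N, CH2Cl2, −78 to 0 °C; filtration through Et3N-deactivated silica
Reagents that add atoms: diisopropylsilyl bis(trifluoromethanesulfonate), CC(C)[Si](OS(=O)(=O)C(F)(F)F)(OS(=O)(=O)C(F)(F)F)C(C)C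
Why: The bis-triflate silylates O4, its second Si–OTf group then activates the neighbouring carbonyl oxygen so that Et3N removes a methyl proton (the soft enolisation used to make 2-silyloxydienes from 1-acetylcycloalkenes with silyl triflate and amine), and the six-membered ring so formed holds the diene s-cis and replaces two clashing silyl ethers by one compact bridge.

Step 8
Reactants: 10 (tert-butyldimethylsilyloxy)acetaldehyde; 11 ethyl diazoacetate
Product: 12 ethyl 4-(tert-butyldimethylsilyloxy)-2-diazo-3-hydroxybutanoate (racemic)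
Conditions: DBU (0.2 equiv), MeCN, 0 °C to rt
Reagents that add atoms: none
Why: Amidine-catalysed aldol-type addition of the acidic diazoacetate C–H to an aldehyde keeps the diazo group, and the racemic carbinol centre disappears in the next step.

Step 9
Reactants: 12 ethyl 4-(tert-butyldimethylsilyloxy)-2-diazo-3-hydroxybutanoate
Product: 14 ethyl (E)-4-(tert-butyldimethylsilyloxy)-2-diazobut-3-enoate, via trifluoroacetate ester 13 (not isolated)
Conditions: (CF3CO)2O, Et3N, CH2Cl2, −20 to 0 °C; kept cold and used at once
Reagents that add atoms: none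
Why: Acylation of the β-hydroxyl followed by amine-induced 1,2-elimination is the usual dehydration of β-hydroxy-α-diazo esters to vinyldiazoacetates; here only the C10 hydrogens can be lost, the bulky silyloxy group should settle trans to the diazo carbon (E), and prompt use forestalls the slow cyclisation of vinyl diazo compounds to pyrazoles.

Step 10
Reactants: 9 silylene-bridged 2-silyloxydiene; 14 ethyl (E)-4-(tert-butyldimethylsilyloxy)-2-diazobut-3-enoate
Product: 16 ethyl (1S,4R,10R)-10-(tert-butyldimethylsilyloxy)-4,6-(diisopropylsilanediyldioxy)dauca-5,8-dien-14-oate, via spiro-cyclopropane 15 (not isolated)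
Conditions: Rh2(S-DOSP)4 (1 mol %; DOSP = N-(4-dodecylphenylsulfonyl)prolinate), hexanes, 14 (2 equiv) added slowly, −20 °C to rt, then 50 °C
Reagents that add atoms: none
Why: Rh2(S-DOSP)4 takes N2 from 14, and the resulting donor/acceptor vinylcarbenoid adds its carbene carbon C8 in a concerted but asynchronous [2+1] step to the terminal enol-ether bond C6=C7 of 9, forming C7–C8 and the short-lived C6–C8 bond of spiro-cyclopropane 15. The closest known reaction type is the tandem vinylcarbenoid cyclopropanation/divinylcyclopropane Cope rearrangement (formal [4+3] cycloaddition) of vinyldiazoacetates with 2-silyloxydienes and with 1-vinyl-2-methylcycloalkenes. The seven-membered ring closes by a [3,3]-sigmatropic shift through the endo boat transition state, C1–C10 forming while the strained donor–acceptor bond C6–C8 breaks, and the bridge already holds C5=C1 over the three-membered ring so that no unfavourable rotamer has to be reached. C1 is controlled by the face of C6=C7 that receives C8: the bridge can span O4 and O6 only if O6 dips to the α face, which lifts C7 to the β face and exposes its outer β side, and the S catalyst is the enantiomer whose established sense of induction with terminal alkenes should also place the carbene carbon there, so C10 reaches C1 from the β face and C15 ends α, cis to O4. C10 is controlled by alkene geometry: in the boat the E-configured O10 and the ring carbon C2 both point outward, which makes O10 cis to C2 and trans to C15. The step needs attack at the carbene carbon rather than at the vinyl terminus, reaction at C6=C7 rather than at the tetrasubstituted C5=C1, and a cis arrangement of the two alkenyl groups; the substituted vinyl terminus together with hydrocarbon solvent and prolinate catalyst, the steric difference between the two alkenes, and the preference of the bulkier carbon arm of C6 for the vinyl side secure these, and a trans isomer can still invert through reversible opening of the donor–acceptor bond.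

Step 11
Reactants: 16 ethyl (1S,4R,10R)-10-(tert-butyldimethylsilyloxy)-4,6-(diisopropylsilanediyldioxy)dauca-5,8-dien-14-oate
Product: 17 (1S,4R,10R)-10-(tert-butyldimethylsilyloxy)-4,6-(diisopropylsilanediyldioxy)dauca-5,8-dien-14-ol
Conditions: iBu2AlH, CH2Cl2, −78 °C; Rochelle salt work-up
Reagents that add atoms: none
Why: Low-temperature iBu2AlH reduction of an α,β-unsaturated ester gives the allylic alcohol by 1,2-reduction, and C6 stays masked as an enol ether so that no ketone competes.

Step 12
Reactants: 17 (1S,4R,10R)-10-(tert-butyldimethylsilyloxy)-4,6-(diisopropylsilanediyldioxy)dauca-5,8-dien-14-ol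
Product: 19 (1S,4R,10R)-10-(tert-butyldimethylsilyloxy)-4,6-(diisopropylsilanediyldioxy)dauca-5,8-diene, via allylic mesylate 18 (not isolated)
Conditions: MsCl, Et3N, THF, −40 °C; LiEt3BH, −40 to 0 °C
Reagents that add atoms: none
Why: Sulfonylation followed by direct SN2 hydride displacement with LiEt3BH is a standard deoxygenation of primary allylic alcohols, and attack at the CH2 terminus is favoured over SN2′ attack at C9, which is shielded by the neopentylic C10, so C8=C9 stays in place.

Step 13
Reactants: 19 (1S,4R,10R)-10-(tert-butyldimethylsilyloxy)-4,6-(diisopropylsilanediyldioxy)dauca-5,8-diene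
Product: 21 (1S,4R,5R,10R)-10-(tert-butyldimethylsilyloxy)-4-hydroxydauc-8-en-6-one, via fluorosilyl ether 20 (not isolated)
Conditions: Et3N·3HF, THF, −20 to 0 °C
Reagents that add atoms: none
Why: Buffered fluoride cleaves the more labile enol Si–O bond first, so C5 is protonated while O4 still carries the bulky diisopropylsilyl residue and the α face is screened by that group and by C15; the proton should therefore arrive on the β face (H5 trans to C15), which is also the more stable epimer because C6 then lies trans to the isopropyl group, and the near-neutral medium avoids β-elimination of O4 and drift of C8=C9 into conjugation, which is why no base equilibration is planned.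

Step 14
Reactants: 21 (1S,4R,5R,10R)-10-(tert-butyldimethylsilyloxy)-4-hydroxydauc-8-en-6-one
Product: 22 (1S,4R,5S,6S,10R)-10-(tert-butyldimethylsilyloxy)dauc-8-ene-4,6-diol
Conditions: Me4NBH(OAc)3, MeCN–AcOH, −30 to −10 °C
Reagents that add atoms: none
Why: In this Evans–Saksena reduction O4 replaces an acetate on boron and the alkoxyborohydride delivers hydride intramolecularly to the α face of the C6 carbonyl, setting O6 β, while the free reagent reduces neither the alkene nor any C5 epimer, in which O4 and C6 are trans on the five-membered ring.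

Step 15
Reactants: 22 (1S,4R,5S,6S,10R)-10-(tert-butyldimethylsilyloxy)dauc-8-ene-4,6-diol; 23 4-methoxybenzoyl chloride
Product: 24 (1S,4R,5S,6S,10R)-10-(tert-butyldimethylsilyloxy)-4-hydroxydauc-8-en-6-yl 4-methoxybenzoate
Conditions: DMAP (0.2 equiv), Et3N, CH2Cl2, rt
Reagents that add atoms: none
Why: DMAP-catalysed acylation distinguishes the secondary C6 alcohol from the unreactive tertiary C4 alcohol, and O10 is still silylated.

Step 16
Reactants: 24 (1S,4R,5S,6S,10R)-10-(tert-butyldimethylsilyloxy)-4-hydroxydauc-8-en-6-yl 4-methoxybenzoate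
Product: 25 (1S,4R,5S,6S,10R)-4,10-dihydroxydauc-8-en-6-yl 4-methoxybenzoate (target)
Conditions: HF·pyridine, pyridine, THF, 0 °C to rt
Reagents that add atoms: none
Why: Fluoride-mediated cleavage of the last silyl ether under mildly acidic conditions avoids acyl migration and ester hydrolysis and leaves all five stereocentres untouched.

Compound list
1 | (S)-terpinen-4-ol | C1C[C@@](O)(C(C)C)CC=C1C | starting material
2 | (S)-terpinen-4-yl triethylsilyl ether | C1C[C@@](O[Si](CC)(CC)CC)(C(C)C)CC=C1C | intermediate
3 | secondary ozonide of 2 (1,2,4-trioxolane across the future C1 and C6) | CC12CC[C@@](O[Si](CC)(CC)CC)(C(C)C)CC(OO1)O2 | intermediate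
4 | (S)-6-oxo-3-(propan-2-yl)-3-(triethylsilyloxy)heptanal | CC(=O)CC[C@@](O[Si](CC)(CC)CC)(C(C)C)CC=O | intermediate
5 | (R)-2-methyl-5-(propan-2-yl)-5-(triethylsilyloxy)cyclopent-1-ene-1-carbaldehyde | O=CC1=C(C)CC[C@@]1(O[Si](CC)(CC)CC)C(C)C | intermediate
6 | 1-[(R)-2-methyl-5-(propan-2-yl)-5-(triethylsilyloxy)cyclopent-1-en-1-yl]ethan-1-ol, both carbinol epimers | CC(O)C1=C(C)CC[C@@]1(O[Si](CC)(CC)CC)C(C)C | intermediate
7 | 1-[(R)-2-methyl-5-(propan-2-yl)-5-(triethylsilyloxy)cyclopent-1-en-1-yl]ethan-1-one | CC(=O)C1=C(C)CC[C@@]1(O[Si](CC)(CC)CC)C(C)C | intermediate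
8 | 1-[(R)-5-hydroxy-2-methyl-5-(propan-2-yl)cyclopent-1-en-1-yl]ethan-1-one | CC(=O)C1=C(C)CC[C@@]1(O)C(C)C | intermediate
9 | (7aR)-5-methyl-4-methylidene-2,2,7a-tri(propan-2-yl)-4,6,7,7a-tetrahydrocyclopenta[d][1,3,2]dioxasiline (diene C7=C6–C5=C1, O4 and O6 joined by iPr2Si) | C=C1O[Si](C(C)C)(C(C)C)O[C@@]2(C(C)C)CCC(C)=C12 | intermediate
10 | (tert-butyldimethylsilyloxy)acetaldehyde | O=CCO[Si](C)(C)C(C)(C)C | starting material
11 | ethyl diazoacetate | CCOC(=O)C=[N+]=[N-] | starting material
12 | ethyl 4-(tert-butyldimethylsilyloxy)-2-diazo-3-hydroxybutanoate, racemic | CCOC(=O)C(=[N+]=[N-])C(O)CO[Si](C)(C)C(C)(C)C | intermediate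
13 | ethyl 4-(tert-butyldimethylsilyloxy)-2-diazo-3-(trifluoroacetoxy)butanoate | CCOC(=O)C(=[N+]=[N-])C(OC(=O)C(F)(F)F)CO[Si](C)(C)C(C)(C)C | intermediate
14 | ethyl (E)-4-(tert-butyldimethylsilyloxy)-2-diazobut-3-enoate | CCOC(=O)C(=[N+]=[N-])/C=C/O[Si](C)(C)C(C)(C)C | intermediate
15 | (4R,6R,8S) spiro-cyclopropane C6–C7–C8, with C8 on the β face, the silyloxyvinyl group cis to C5 and the ester cis to O6 | CCOC(=O)[C@]1(/C=C/O[Si](C)(C)C(C)(C)C)C[C@]12O[Si](C(C)C)(C(C)C)O[C@@]3(C(C)C)CCC(C)=C23 | intermediate
16 | ethyl (1S,4R,10R)-10-(tert-butyldimethylsilyloxy)-4,6-(diisopropylsilanediyldioxy)dauca-5,8-dien-14-oate | C1C(C(=O)OCC)=C[C@@H](O[Si](C)(C)C(C)(C)C)[C@@]2(C)CC[C@@]3(O[Si](C(C)C)(C(C)C)OC1=C23)C(C)C | intermediate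
17 | (1S,4R,10R)-10-(tert-butyldimethylsilyloxy)-4,6-(diisopropylsilanediyldioxy)dauca-5,8-dien-14-ol | C1C(CO)=C[C@@H](O[Si](C)(C)C(C)(C)C)[C@@]2(C)CC[C@@]3(O[Si](C(C)C)(C(C)C)OC1=C23)C(C)C | intermediate
18 | 14-methanesulfonate of 17 | C1C(COS(C)(=O)=O)=C[C@@H](O[Si](C)(C)C(C)(C)C)[C@@]2(C)CC[C@@]3(O[Si](C(C)C)(C(C)C)OC1=C23)C(C)C | intermediate
19 | (1S,4R,10R)-10-(tert-butyldimethylsilyloxy)-4,6-(diisopropylsilanediyldioxy)dauca-5,8-diene | C1C(C)=C[C@@H](O[Si](C)(C)C(C)(C)C)[C@@]2(C)CC[C@@]3(O[Si](C(C)C)(C(C)C)OC1=C23)C(C)C | intermediate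
20 | (1S,4R,5R,10R)-10-(tert-butyldimethylsilyloxy)-4-[fluorodi(propan-2-yl)silyloxy]dauc-8-en-6-one | O=C1CC(C)=C[C@@H](O[Si](C)(C)C(C)(C)C)[C@@]2(C)CC[C@@](O[Si](F)(C(C)C)C(C)C)(C(C)C)[C@H]12 | intermediate
21 | (1S,4R,5R,10R)-10-(tert-butyldimethylsilyloxy)-4-hydroxydauc-8-en-6-one | O=C1CC(C)=C[C@@H](O[Si](C)(C)C(C)(C)C)[C@@]2(C)CC[C@@](O)(C(C)C)[C@H]12 | intermediate
22 | (1S,4R,5S,6S,10R)-10-(tert-butyldimethylsilyloxy)dauc-8-ene-4,6-diol | O[C@H]1CC(C)=C[C@@H](O[Si](C)(C)C(C)(C)C)[C@@]2(C)CC[C@@](O)(C(C)C)[C@H]12 | intermediate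
23 | 4-methoxybenzoyl chloride | COc1ccc(C(=O)Cl)cc1 | starting material
24 | (1S,4R,5S,6S,10R)-10-(tert-butyldimethylsilyloxy)-4-hydroxydauc-8-en-6-yl 4-methoxybenzoate | COc1ccc(C(=O)O[C@H]2CC(C)=C[C@@H](O[Si](C)(C)C(C)(C)C)[C@@]3(C)CC[C@@](O)(C(C)C)[C@H]23)cc1 | intermediate
25 | (1S,4R,5S,6S,10R)-4,10-dihydroxydauc-8-en-6-yl 4-methoxybenzoate, equal to (3R,3aS,4S,8R,8aS)-3,8-dihydroxy-6,8a-dimethyl-3-(propan-2-yl)-1,2,3,3a,4,5,8,8a-octahydroazulen-4-yl 4-methoxybenzoate | COc1ccc(C(=O)O[C@H]2CC(C)=C[C@@H](O)[C@@]3(C)CC[C@@](O)(C(C)C)[C@H]23)cc1 | target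

Total steps: 16. Longest linear sequence: 14 (steps 1 to 7 and 10 to 16); the diazo ester branch (steps 8 and 9) joins at step 10.

Steps most likely to fail

1. Step 10. Four processes could defeat the key step:
- The nucleophilic enol ether may attack the oxygen-stabilised vinyl terminus of the carbenoid instead of undergoing cyclopropanation.
- The donor–acceptor cyclopropane may open heterolytically and end in silyl transfer instead of the sigmatropic shift.
- The rigid bicyclic diene may fit the catalyst pocket poorly, with loss of rate and facial selectivity.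
- The bridge may be lost by hydrolysis.

The fallback gives up the tether and relies on catalyst control alone with a freely rotating diene that carries two separate silyl groups. It sets out from 7. TBSOTf and Et3N in CH2Cl2 give the untethered 2-silyloxydiene F1. Slow addition of 14 to F1 and Rh2(S-DOSP)4 or Rh2(R-PTAD)4 (PTAD = (1-adamantyl)(N-phthalimido)acetate) in hexanes should lead through the cis-divinylcyclopropane F2 to the bicyclic ester F3. Then iBu2AlH gives the allylic alcohol F4, MsCl and Et3N its mesylate F5, and LiEt3BH the C14-methyl diene F6. HF·pyridine finally removes the enol silyl group and the triethylsilyl ether in one operation, and the sequence comes back to the route at 21.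

2. Step 7. The crowded tertiary alcohol may silylate sluggishly. A γ-proton (on C15 or C2) may be removed in place of a methyl proton, giving the linear dienol ether. Intermolecular siloxane formation may compete, and the product may hydrolyse on isolation.

The fallback replaces soft by hard enolisation and makes the two Si–O bonds in separate operations. It sets out from 8. One equivalent of nBuLi at −78 °C followed by excess iPr2SiCl2 gives the chlorosilyl ether F7. After the surplus dichlorosilane is removed in vacuo, KN(SiMe3)2 in THF at −78 °C forms the kinetic cross-conjugated enolate of the methyl ketone. This enolate closes on the Si–Cl bond, and the sequence comes back at 9.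

3. Step 13. C5 may be protonated from the α face, the tertiary aldol may dehydrate, C8=C9 may migrate into conjugation with the ketone, or the C10 silyl ether may be lost early. Repair by base is not available, because enolisation toward C7 is far faster than toward the hindered C5.

The fallback uses a preformed metal enolate and an external bulky proton source. It sets out from 19. MeLi in THF (−78 to −30 °C) displaces the enolate from silicon and gives the lithium enolate F8, whose O4 now bears a methyldiisopropylsilyl group on the α face. A quench at −78 °C with 2,6-di-tert-butyl-4-methylphenol should protonate C5 kinetically from the open β face to give the silyloxy ketone F9. HF·pyridine at 0 °C then frees O4, and the sequence comes back at 21.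

Further compounds
F1 | step 10 | (R)-tert-butyldimethyl({1-[2-methyl-5-(propan-2-yl)-5-(triethylsilyloxy)cyclopent-1-en-1-yl]ethenyl}oxy)silane | C=C(O[Si](C)(C)C(C)(C)C)C1=C(C)CC[C@@]1(O[Si](CC)(CC)CC)C(C)C
F2 | step 10 | untethered cis-divinylcyclopropane (C8 on the β side, silyloxyvinyl group cis to the cyclopentenyl group) | CCOC(=O)[C@]1(/C=C/O[Si](C)(C)C(C)(C)C)C[C@@]1(O[Si](C)(C)C(C)(C)C)C2=C(C)CC[C@@]2(O[Si](CC)(CC)CC)C(C)C
F3 | step 10 | ethyl (1S,4R,10R)-6,10-bis(tert-butyldimethylsilyloxy)-4-(triethylsilyloxy)dauca-5,8-dien-14-oate | C1C(C(=O)OCC)=C[C@@H](O[Si](C)(C)C(C)(C)C)[C@@]2(C)CC[C@@](O[Si](CC)(CC)CC)(C(C)C)C2=C1O[Si](C)(C)C(C)(C)C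
F4 | step 10 | (1S,4R,10R)-6,10-bis(tert-butyldimethylsilyloxy)-4-(triethylsilyloxy)dauca-5,8-dien-14-ol | C1C(CO)=C[C@@H](O[Si](C)(C)C(C)(C)C)[C@@]2(C)CC[C@@](O[Si](CC)(CC)CC)(C(C)C)C2=C1O[Si](C)(C)C(C)(C)C
F5 | step 10 | 14-methanesulfonate of F4 | C1C(COS(C)(=O)=O)=C[C@@H](O[Si](C)(C)C(C)(C)C)[C@@]2(C)CC[C@@](O[Si](CC)(CC)CC)(C(C)C)C2=C1O[Si](C)(C)C(C)(C)C
F6 | step 10 | (1S,4R,10R)-6,10-bis(tert-butyldimethylsilyloxy)-4-(triethylsilyloxy)dauca-5,8-diene | C1C(C)=C[C@@H](O[Si](C)(C)C(C)(C)C)[C@@]2(C)CC[C@@](O[Si](CC)(CC)CC)(C(C)C)C2=C1O[Si](C)(C)C(C)(C)C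
F7 | step 7 | 1-[(R)-5-{[chlorodi(propan-2-yl)silyl]oxy}-2-methyl-5-(propan-2-yl)cyclopent-1-en-1-yl]ethan-1-one | CC(=O)C1=C(C)CC[C@@]1(O[Si](Cl)(C(C)C)C(C)C)C(C)C
F8 | step 13 | lithium (1S,4R,10R)-10-(tert-butyldimethylsilyloxy)-4-[methyldi(propan-2-yl)silyloxy]dauca-5,8-dien-6-olate | C1C(C)=C[C@@H](O[Si](C)(C)C(C)(C)C)[C@@]2(C)CC[C@@](O[Si](C)(C(C)C)C(C)C)(C(C)C)C2=C1[O-].[Li+]
F9 | step 13 | (1S,4R,5R,10R)-10-(tert-butyldimethylsilyloxy)-4-[methyldi(propan-2-yl)silyloxy]dauc-8-en-6-one | O=C1CC(C)=C[C@@H](O[Si](C)(C)C(C)(C)C)[C@@]2(C)CC[C@@](O[Si](C)(C(C)C)C(C)C)(C(C)C)[C@H]12
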